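The plan rests on cutting the C(sp2)–C(sp3) bond between C4 of the anisole ring A (the carbon para to OMe) and the neighbouring CH2 of the ethylene bridge to the meta-phenylene ring D. This exploits the Ar(A)–CH2–CH2–Ar(D) unit as the retron of an aryl halide plus a styrene. The key step is a one-pot 9-BBN hydroboration and intramolecular B-alkyl Suzuki–Miyaura coupling: it turns an open-chain tetra-aryl bis-ether, bearing bromine at ring A C4 and a vinyl group on ring D, into the 19-membered bis(bibenzyl) macrocycle with the bridge already saturated. The other ethylene bridge is built by the same tactic intermolecularly (aryl iodide before aryl bromide), and both diaryl ethers come from Chan–Lam couplings.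

Key step: step 5

Assumption: the target has no stereocentre, and compounds 1, 2, 4, 8 and 9-BBN are taken as catalogue materials. Ring letters: A = methoxy-bearing ring, B = para-phenylene, C = hydroxy-bearing ring, D = meta-phenylene.

Step 1
Reactants: 1 5-bromo-2-methoxyphenol; 2 (4-iodophenyl)boronic acid
Product: 3 4-bromo-2-(4-iodophenoxy)-1-methoxybenzene
Conditions: Cu(OAc)2 (1 equiv), pyridine, 4 Å MS, CH2Cl2, air (terminal oxidant), rt
Reagents that add atoms: none
Why: Chan–Lam O-arylation of the phenol by the arylboronic acid runs at room temperature, where neither the C–Br nor the C–I bond should be touched by copper.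

Step 2
Reactants: 4 4-(benzyloxy)-3-hydroxybenzaldehyde
Product: 5 2-(benzyloxy)-5-ethenylphenol
Conditions: Ph3PCH3Br (2.5 equiv), KOtBu (2.5 equiv), THF, 0 °C to rt; aq NH4Cl
Reagents that add atoms: methyltriphenylphosphonium bromide, C[P+](c1ccccc1)(c1ccccc1)c1ccccc1.[Br-]
Why: Wittig methylenation with excess non-stabilised ylide, the first equivalent of base being taken up by the phenol, should convert the aldehyde into the terminal alkene.

Step 3
Reactants: 5 2-(benzyloxy)-5-ethenylphenol; 3 4-bromo-2-(4-iodophenoxy)-1-methoxybenzene
Product: 7 2-(benzyloxy)-5-{2-[4-(5-bromo-2-methoxyphenoxy)phenyl]ethyl}phenol, via O-boryl B-alkyl-9-BBN borane 6 (not isolated)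
Conditions: 9-BBN (2.2 equiv), THF, 0 °C to rt; then 3 (0.9 equiv), PdCl2(dppf) (5 mol%), 3 M aq NaOH, THF, rt
Reagents that add atoms: none
Why: Anti-Markovnikov hydroboration of the styrene (one further equivalent of 9-BBN is consumed by the phenol O–H) followed by B-alkyl Suzuki–Miyaura coupling, in which Pd(0) should insert into the C–I bond of 3 far faster than into the electron-rich C–Br bond at room temperature.

Step 4
Reactants: 7 2-(benzyloxy)-5-{2-[4-(5-bromo-2-methoxyphenoxy)phenyl]ethyl}phenol; 8 (3-ethenylphenyl)boronic acid
Product: 9 1-(benzyloxy)-4-{2-[4-(5-bromo-2-methoxyphenoxy)phenyl]ethyl}-2-(3-ethenylphenoxy)benzene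
Conditions: 8 (2.5 equiv), Cu(OAc)2 (1 equiv), pyridine, 4 Å MS, CH2Cl2, air (terminal oxidant), rt
Reagents that add atoms: none
Why: Chan–Lam O-arylation at room temperature should tolerate the aryl bromide, the benzyl ether and the styrene, and so brings in ring D with its vinyl group only after the first borane step is over.

Step 5
Reactants: 9 1-(benzyloxy)-4-{2-[4-(5-bromo-2-methoxyphenoxy)phenyl]ethyl}-2-(3-ethenylphenoxy)benzene
Product: 11 macrocyclic benzyl ether (the target with OBn in place of OH on ring C), via B-alkyl-9-BBN borane 10 (not isolated)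
Conditions: 9-BBN (1.5 equiv), THF, rt; then syringe-pump addition (12 h) to Pd(OAc)2 (10 mol%), SPhos (20 mol%), K3PO4 (3 equiv), THF/H2O, 65 °C, final about 2 mM
Reagents that add atoms: none
Why: 9-BBN adds to the ring-D styrene with anti-Markovnikov regiochemistry to give the primary alkylborane 10; Pd(0)/SPhos then inserts into the single C–Br bond at ring A C4, base-assisted transmetalation moves the primary alkyl group from boron to palladium, and reductive elimination forms the aryl–CH2 bond. The closest known reaction type is the macrocyclising B-alkyl Suzuki–Miyaura coupling used for cyclophanes and macrolides. The 19-membered ring (shortest path) closes end to end by reductive elimination from a 20-membered aryl(alkyl)palladacycle, the two diaryl ether hinges letting the chain fold without strain. No stereocentre is formed. The step needs ring closure to beat oligomerisation and β-hydride elimination: slow addition keeps the open borane dilute, and the bulky electron-rich biarylphosphine should speed both oxidative addition into the electron-rich C–Br bond and reductive elimination. The site of the new bond is fixed, because the substrate holds only one C–Br bond and one C–B bond.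

Step 6
Reactants: 11 macrocyclic benzyl ether
Product: 12 CNP0132125.0 (target)
Conditions: H2 (1 atm), 10% Pd/C, EtOAc/MeOH, rt
Reagents that add atoms: none
Why: Hydrogenolysis of the benzyl ether over Pd/C should free the ring-C phenol while the methyl ether, the diaryl ethers and the saturated bridges stay inert.

Compound list
1 | 5-bromo-2-methoxyphenol | COc1ccc(Br)cc1O | starting material
2 | (4-iodophenyl)boronic acid | OB(O)c1ccc(I)cc1 | starting material
3 | 4-bromo-2-(4-iodophenoxy)-1-methoxybenzene | COc1ccc(Br)cc1Oc1ccc(I)cc1 | intermediate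
4 | 4-(benzyloxy)-3-hydroxybenzaldehyde | O=Cc1ccc(OCc2ccccc2)c(O)c1 | starting material
5 | 2-(benzyloxy)-5-ethenylphenol | C=Cc1ccc(OCc2ccccc2)c(O)c1 | intermediate
6 | 9-{2-(benzyloxy)-5-[2-(9-borabicyclo[3.3.1]nonan-9-yl)ethyl]phenoxy}-9-borabicyclo[3.3.1]nonane (not isolated) | c1ccccc1COc1ccc(CCB2C3CCCC2CCC3)cc1OB1C2CCCC1CCC2 | intermediate
7 | 2-(benzyloxy)-5-{2-[4-(5-bromo-2-methoxyphenoxy)phenyl]ethyl}phenol | COc1ccc(Br)cc1Oc1ccc(CCc2ccc(OCc3ccccc3)c(O)c2)cc1 | intermediate
8 | (3-ethenylphenyl)boronic acid | C=Cc1cccc(B(O)O)c1 | starting material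
9 | 1-(benzyloxy)-4-{2-[4-(5-bromo-2-methoxyphenoxy)phenyl]ethyl}-2-(3-ethenylphenoxy)benzene | COc1ccc(Br)cc1Oc1ccc(CCc2ccc(OCc3ccccc3)c(Oc3cccc(C=C)c3)c2)cc1 | intermediate
10 | B-alkyl-9-BBN borane of 9, boron on the terminal carbon of the former vinyl group (not isolated) | COc1ccc(Br)cc1Oc1ccc(CCc2ccc(OCc3ccccc3)c(Oc3cccc(CCB4C5CCCC4CCC5)c3)c2)cc1 | intermediate
11 | macrocyclic benzyl ether: 19-membered bis(bibenzyl) bis(diaryl ether), ring C carrying OBn | COc1ccc2cc1Oc1ccc(cc1)CCc1ccc(OCc3ccccc3)c(c1)Oc1cccc(c1)CC2 | intermediate
12 | CNP0132125.0: 19-membered bis(bibenzyl) bis(diaryl ether) with OMe on ring A and OH on ring C | COc1ccc2cc1Oc1ccc(cc1)CCc1ccc(O)c(c1)Oc1cccc(c1)CC2 | target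

Total step count: 6. Longest linear sequence: 5 steps (steps 1, 3, 4, 5, 6 or steps 2, 3, 4, 5, 6).

Steps most likely to fail

Step 5. Intermolecular coupling may outrun ring closure and give oligomers, or the alkylborane may be lost by protodeboronation or β-hydride elimination before the slow oxidative addition into the electron-rich C–Br bond. The fallback sets out from 9 and makes the same ring A C4–carbon bond by an intramolecular Mizoroki–Heck reaction (Pd(OAc)2, P(o-tol)3, K2CO3, Bu4NBr, DMF, 100 °C, high dilution). This should give the macrocyclic (E)-stilbene benzyl ether F1. Hydrogenation over Pd/C (H2, EtOAc/MeOH) should then saturate the alkene and cleave the benzyl ether in one operation, so the fallback comes back to the route at 12.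

Step 3. The catalyst may fail to discriminate fully between the C–I and C–Br bonds, which would lead to chain growth, or the hydroboration may stay incomplete because the phenol consumes borane. The fallback sets out from 3 and 5 and joins them by a ligand-free, phase-transfer Mizoroki–Heck reaction (Pd(OAc)2, Bu4NCl, NaHCO3, DMF, 60 °C), in which only the iodide should react, to give the (E)-stilbene F2. Diimide reduction (TsNHNH2, NaOAc, DME/H2O, reflux) should saturate the alkene without touching the C–Br bond or the benzyl ether, and the fallback comes back to the route at 7.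

Step 4. O-Arylation of the ortho-substituted phenol may be slow, so that protodeboronation or homocoupling of the boronic acid, or polymerisation of the styrene, takes over. The fallback sets out from 7 and uses an Ullmann ether coupling with commercial 3-iodobenzaldehyde (CuI, picolinic acid, K3PO4, DMSO, 80 °C), the aryl iodide reacting ahead of the electron-rich ring-A bromide, to give the aldehyde 3-[2-(benzyloxy)-5-{2-[4-(5-bromo-2-methoxyphenoxy)phenyl]ethyl}phenoxy]benzaldehyde F3. Wittig methylenation (Ph3PCH3Br, KOtBu, THF, 0 °C to rt) then brings the fallback back to the route at 9.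

Further compounds
F1 | step 5 | macrocyclic (E)-stilbene benzyl ether (ring A C4 joined to ring D through CH=CH) | COc1ccc(/C=C/c2cccc(Oc3cc(CCc4ccc(O5)cc4)ccc3OCc3ccccc3)c2)cc15
F2 | step 3 | 2-(benzyloxy)-5-{(E)-2-[4-(5-bromo-2-methoxyphenoxy)phenyl]ethenyl}phenol | COc1ccc(Br)cc1Oc1ccc(/C=C/c2ccc(OCc3ccccc3)c(O)c2)cc1
F3 | step 4 | 3-[2-(benzyloxy)-5-{2-[4-(5-bromo-2-methoxyphenoxy)phenyl]ethyl}phenoxy]benzaldehyde | COc1ccc(Br)cc1Oc1ccc(CCc2ccc(OCc3ccccc3)c(Oc3cccc(C=O)c3)c2)cc1
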